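The SMILES has no stereocentre and no stereogenic double bond, so the target is achiral and no stereocontrol is needed. Compound 1 is assumed to be bought; it is the phenol intermediate of the insecticide bendiocarb.

## Retrosynthetic overview
- Ring C (the 4-pyranone) is the only ring built, and it is built last. C2 is inserted as a one-carbon unit into a 2,4-dihydroxyphenyl benzyl ketone, and the catechol ketal is hydrolysed in the same pot.
- The key disconnection is C3–C1' (the CH2–aryl bond of that ketone). The α-carbon of resacetophenone is inverted to an iodine(III) enolonium (a2 synthon) and attacked by an unfunctionalised C–H of the electron-rich B-ring arene. Both carbons are natural nucleophiles.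
- The B-ring arene comes from an aromatic Claisen rearrangement of a prenyl ether, which delivers the 1,1-dimethylallyl group ortho to oxygen, followed by O-methylation.
- Rings A and B and the temporary dioxolane are bought.

## Route

Step 1
Reactants: 1 2,2-dimethyl-1,3-benzodioxol-4-ol; 2 prenyl bromide (1-bromo-3-methylbut-2-ene)
Product: 3 2,2-dimethyl-4-(3-methylbut-2-enyloxy)-1,3-benzodioxole
Conditions: K2CO3 (1.5 equiv), acetone, reflux, 6 h
Reagents that add atoms: none
Why: Williamson ether synthesis, in which the only free phenol is deprotonated and displaces bromide from the primary allylic halide by SN2 at oxygen while the ketal is inert to base; no stereocentre is formed.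

Step 2
Reactants: 3 2,2-dimethyl-4-(3-methylbut-2-enyloxy)-1,3-benzodioxole
Product: 5 4-methoxy-2,2-dimethyl-5-(2-methylbut-3-en-2-yl)-1,3-benzodioxole, via Claisen phenol 4 (not isolated)
Conditions: degassed DMF, 180 °C (sealed tube or µW), 1–2 h; cool to rt; K2CO3 (3 equiv), MeI (3 equiv), rt → 40 °C, 12 h
Reagents that add atoms: iodomethane, SMILES CI
Why: The aromatic Claisen rearrangement ([3,3]-sigmatropic) can reach only C5, because the other ortho position is the oxygen-bearing ring-fusion carbon, so the prenyl group arrives inverted as 1,1-dimethylallyl, and Williamson O-methylation in the same pot removes the O–H that feeds the abnormal Claisen and dihydrobenzofuran pathways; no stereocentre is formed.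

Step 3
Reactants: 6 2',4'-dihydroxyacetophenone (resacetophenone)
Product: 7 1-[2,4-bis(trimethylsilyloxy)phenyl]-1-(trimethylsilyloxy)ethene
Conditions: TMSOTf (3.5 equiv), Et3N (4.5 equiv), CH2Cl2, 0 °C → rt, 2 h; dilute with pentane, decant from the salt, concentrate, use at once
Reagents that add atoms: trimethylsilyl trifluoromethanesulfonate, SMILES C[Si](C)(C)OS(=O)(=O)C(F)(F)F
Why: Soft enolisation and silylation, in which TMSOTf/Et3N caps both phenols and converts the methyl ketone (only one enolisable side) into its TMS enol ether in one operation; no stereocentre is formed.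

Step 4 (key step)
Reactants: 7 1-[2,4-bis(trimethylsilyloxy)phenyl]-1-(trimethylsilyloxy)ethene; 5 4-methoxy-2,2-dimethyl-5-(2-methylbut-3-en-2-yl)-1,3-benzodioxole
Product: 10 1-(2,4-dihydroxyphenyl)-2-[7-methoxy-2,2-dimethyl-6-(2-methylbut-3-en-2-yl)-1,3-benzodioxol-4-yl]ethanone, via enolonium species 8 (not isolated), via bis-TMS deoxybenzoin 9 (not isolated)
Conditions: PhI(OH)OTs (1.2 equiv), BF3·OEt2 (1.2 equiv), CH2Cl2, −78 °C; add 7 (1.2 equiv), 10 min; add 5 (1.0 equiv), −78 → −20 °C, 2 h; cold sat. aq NaHCO3; crude in THF–10% aq citric acid, rt, 30 min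
Reagents that add atoms: none
Why: Proposed new method: Koser's reagent/BF3·OEt2 converts the enol silane into a discrete iodine(III) enolate (enolonium) at −78 °C before any oxidisable partner is present, and the arene then attacks the umpoled α-CH2 in a Friedel–Crafts-type displacement with reductive loss of PhI; attack occurs at C7 of 5 because that site is ortho to the planar dioxole oxygen and para to OMe, the only other C–H (C6) is shielded by the adjacent quaternary carbon, and the neopentyl-type vinyl group is far less nucleophilic than the ring; the closest known reaction types are the two-stage enolonium α-arylation of ketone TMS enol ethers with electron-rich (hetero)arenes and the C-alkylations of phenacyl(phenyl)iodonium salts, and the new elements are a pyrogallol-ether nucleophile and an ortho-silyloxy aryl ketone; no stereocentre is formed.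

Step 5
Reactants: 10 1-(2,4-dihydroxyphenyl)-2-[7-methoxy-2,2-dimethyl-6-(2-methylbut-3-en-2-yl)-1,3-benzodioxol-4-yl]ethanone
Product: 13 3-[2,3-dihydroxy-4-methoxy-5-(2-methylbut-3-en-2-yl)phenyl]-7-hydroxy-4H-chromen-4-one (target), via enaminone 11 (not isolated), via isoflavone acetonide 12 (not isolated)
Conditions: Me2NCH(OMe)2 (2 equiv), THF, 65 °C, 3 h; evaporate; degassed 3 M aq HCl–MeOH (1:3), 60 °C, N2, 4–8 h
Reagents that add atoms: N,N-dimethylformamide dimethyl acetal, SMILES COC(OC)N(C)C
Why: Formamide-acetal (enaminone) isoflavone annulation, in which the doubly activated CH2 condenses with DMF-DMA, the 2-OH adds and expels Me2NH to close the 4-pyranone, and aqueous acid then closes any remaining enaminone and hydrolyses the catechol ketal at an acidity that does not protonate a monosubstituted alkene or cleave the aryl methyl ether; no stereocentre is formed.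

## Compound list
1 | 2,2-dimethyl-1,3-benzodioxol-4-ol | CC1(C)Oc2cccc(O)c2O1 | starting material
2 | prenyl bromide (1-bromo-3-methylbut-2-ene) | CC(C)=CCBr | starting material
3 | 2,2-dimethyl-4-(3-methylbut-2-enyloxy)-1,3-benzodioxole | CC(C)=CCOc1cccc2OC(C)(C)Oc12 | intermediate
4 | 2,2-dimethyl-5-(2-methylbut-3-en-2-yl)-1,3-benzodioxol-4-ol (Claisen phenol, not isolated) | C=CC(C)(C)c1ccc2OC(C)(C)Oc2c1O | intermediate
5 | 4-methoxy-2,2-dimethyl-5-(2-methylbut-3-en-2-yl)-1,3-benzodioxole | C=CC(C)(C)c1ccc2OC(C)(C)Oc2c1OC | intermediate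
6 | 2',4'-dihydroxyacetophenone | CC(=O)c1ccc(O)cc1O | starting material
7 | 1-[2,4-bis(trimethylsilyloxy)phenyl]-1-(trimethylsilyloxy)ethene | C=C(O[Si](C)(C)C)c1ccc(O[Si](C)(C)C)cc1O[Si](C)(C)C | intermediate
8 | enolonium species, drawn as the O-bound phenyl(tosyloxy)-λ3-iodanyl enolate (the C-bound α-phenyliodonio ketone is the equivalent form; not isolated) | C=C(O[I](c1ccccc1)OS(=O)(=O)c1ccc(C)cc1)c1ccc(O[Si](C)(C)C)cc1O[Si](C)(C)C | intermediate
9 | 1-[2,4-bis(trimethylsilyloxy)phenyl]-2-[7-methoxy-2,2-dimethyl-6-(2-methylbut-3-en-2-yl)-1,3-benzodioxol-4-yl]ethanone (not isolated) | O=C(Cc1cc(C(C)(C)C=C)c(OC)c2OC(C)(C)Oc12)c1ccc(O[Si](C)(C)C)cc1O[Si](C)(C)C | intermediate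
10 | 1-(2,4-dihydroxyphenyl)-2-[7-methoxy-2,2-dimethyl-6-(2-methylbut-3-en-2-yl)-1,3-benzodioxol-4-yl]ethanone | O=C(Cc1cc(C(C)(C)C=C)c(OC)c2OC(C)(C)Oc12)c1ccc(O)cc1O | intermediate
11 | 3-(dimethylamino)-1-(2,4-dihydroxyphenyl)-2-[7-methoxy-2,2-dimethyl-6-(2-methylbut-3-en-2-yl)-1,3-benzodioxol-4-yl]prop-2-en-1-one (push–pull alkene, E/Z not fixed; not isolated) | CN(C)C=C(C(=O)c1ccc(O)cc1O)c1cc(C(C)(C)C=C)c(OC)c2OC(C)(C)Oc12 | intermediate
12 | 7-hydroxy-3-[7-methoxy-2,2-dimethyl-6-(2-methylbut-3-en-2-yl)-1,3-benzodioxol-4-yl]-4H-chromen-4-one (not isolated) | O=c1c(-c2cc(C(C)(C)C=C)c(OC)c3OC(C)(C)Oc23)coc2cc(O)ccc12 | intermediate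
13 | 3-[2,3-dihydroxy-4-methoxy-5-(2-methylbut-3-en-2-yl)phenyl]-7-hydroxy-4H-chromen-4-one (achiral) | C=CC(C)(C)c1cc(-c2coc3cc(O)ccc3c2=O)c(O)c(O)c1OC | target

## Step count
- **Total steps:** 5
- **Longest linear sequence:** 4 (steps 1, 2, 4, 5)

## Three steps most likely to fail

**Step 4.** Three side reactions are the main risks:
- The ortho silyloxy oxygen may close onto the umpoled carbon and give a benzofuran-3-one.
- Tosylate may outrun the arene and give the α-tosyloxy ketone.
- Excess enolonium may attack the vinyl group.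

The fallback sets out from 5 and comes back at 12. It makes the same C3–C1' bond intramolecularly, as an iodine(III)-induced 1,2-aryl shift. Compound 5 is lithiated next to the dioxole oxygen (n-BuLi, TMEDA, THF, 0 °C) to give 7-lithio-4-methoxy-2,2-dimethyl-5-(2-methylbut-3-en-2-yl)-1,3-benzodioxole F1. A DMF quench gives 7-methoxy-2,2-dimethyl-6-(2-methylbut-3-en-2-yl)-1,3-benzodioxole-4-carbaldehyde F2. Claisen–Schmidt condensation with 6 (KOH, EtOH) gives the (E)-2',4'-dihydroxychalcone F3, and Ac2O/pyridine gives the chalcone diacetate F4. PhI(OH)OTs in MeOH/HC(OMe)3 adds methanol at the benzylic carbon and places I(III) on the α-carbon. The electron-rich aryl group then migrates onto that carbon to give the racemic 2-aryl-3,3-dimethoxypropan-1-one diacetate F5. The acid stage of step 5 strips the acetates and closes the pyranone to 12, which goes on to 13.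

**Step 2.** Three side reactions are the main risks:
- A further Cope shift may give the 7-prenyl isomer.
- The abnormal Claisen rearrangement may compete.
- Phenol 4 may cyclise to a dihydrobenzofuran.

The fallback sets out from 1 and comes back at 5. It replaces the sigmatropic step with a cross-coupling. Amine-directed ortho-bromination (NBS, 10 mol % i-Pr2NH, CH2Cl2, 0 °C) gives 5-bromo-2,2-dimethyl-1,3-benzodioxol-4-ol F6. MeI/K2CO3 in DMF gives 5-bromo-4-methoxy-2,2-dimethyl-1,3-benzodioxole F7. A γ-selective (branched) allyl–aryl Suzuki–Miyaura coupling then gives 5, using prenylboronic acid pinacol ester, Pd with a bulky biarylphosphine, K3PO4 and THF–H2O at 40–70 °C.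

**Step 5.** Three problems are the main risks:
- DMF-DMA may methylate the acidic 7-OH.
- Condensation at the hindered CH2 may be slow.
- The acid stage may damage the product.

The fallback sets out from 5 and comes back at 12, which is then isolated. It carries C2 into the key step, so no one-carbon insertion is needed. Commercial 7-hydroxychroman-4-one (O=C1CCOc2cc(O)ccc12) is silylated with TMSOTf/Et3N to give 4,7-bis(trimethylsilyloxy)-2H-chromene F8. PhI(OH)OTs/BF3·OEt2 at −78 °C converts it into the chromanone enolonium F9. Addition of 5 gives the racemic 7-O-TMS isoflavanone F10. Aqueous citric acid work-up gives the racemic 7-hydroxyisoflavanone F11, whose C3 stereocentre is erased in the next operation. DDQ in dioxane at reflux dehydrogenates F11 to 12. Compound 12 is hydrolysed separately (80% aq AcOH, 90 °C, N2) to 13.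

## Further compounds
F1 | step 4 | 7-lithio-4-methoxy-2,2-dimethyl-5-(2-methylbut-3-en-2-yl)-1,3-benzodioxole | [Li]c1cc(C(C)(C)C=C)c(OC)c2OC(C)(C)Oc12
F2 | step 4 | 7-methoxy-2,2-dimethyl-6-(2-methylbut-3-en-2-yl)-1,3-benzodioxole-4-carbaldehyde | O=Cc1cc(C(C)(C)C=C)c(OC)c2OC(C)(C)Oc12
F3 | step 4 | (E)-1-(2,4-dihydroxyphenyl)-3-[7-methoxy-2,2-dimethyl-6-(2-methylbut-3-en-2-yl)-1,3-benzodioxol-4-yl]prop-2-en-1-one | O=C(/C=C/c1cc(C(C)(C)C=C)c(OC)c2OC(C)(C)Oc12)c1ccc(O)cc1O
F4 | step 4 | (E)-chalcone 2',4'-diacetate of F3 | CC(=O)Oc1ccc(C(=O)/C=C/c2cc(C(C)(C)C=C)c(OC)c3OC(C)(C)Oc23)c(OC(C)=O)c1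
F5 | step 4 | rac-1-(2,4-diacetoxyphenyl)-3,3-dimethoxy-2-[7-methoxy-2,2-dimethyl-6-(2-methylbut-3-en-2-yl)-1,3-benzodioxol-4-yl]propan-1-one | COC(OC)C(C(=O)c1ccc(OC(C)=O)cc1OC(C)=O)c1cc(C(C)(C)C=C)c(OC)c2OC(C)(C)Oc12
F6 | step 2 | 5-bromo-2,2-dimethyl-1,3-benzodioxol-4-ol | CC1(C)Oc2ccc(Br)c(O)c2O1
F7 | step 2 | 5-bromo-4-methoxy-2,2-dimethyl-1,3-benzodioxole | COc1c(Br)ccc2OC(C)(C)Oc12
F8 | step 5 | 4,7-bis(trimethylsilyloxy)-2H-chromene | C[Si](C)(C)OC1=CCOc2cc(O[Si](C)(C)C)ccc12
F9 | step 5 | chromanone enolonium, drawn as the O-bound phenyl(tosyloxy)-λ3-iodanyl enolate | Cc1ccc(cc1)S(=O)(=O)O[I](c1ccccc1)OC1=CCOc2cc(O[Si](C)(C)C)ccc12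
F10 | step 5 | rac-3-[7-methoxy-2,2-dimethyl-6-(2-methylbut-3-en-2-yl)-1,3-benzodioxol-4-yl]-7-(trimethylsilyloxy)chroman-4-one | C[Si](C)(C)Oc1ccc2C(=O)C(COc2c1)c1cc(C(C)(C)C=C)c(OC)c2OC(C)(C)Oc12
F11 | step 5 | rac-7-hydroxy-3-[7-methoxy-2,2-dimethyl-6-(2-methylbut-3-en-2-yl)-1,3-benzodioxol-4-yl]chroman-4-one | O=C1c2ccc(O)cc2OCC1c1cc(C(C)(C)C=C)c(OC)c2OC(C)(C)Oc12
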